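Remark: germacrane numbering is used for positions (ring C1–C10, lactone carbons C11–C13, C14 on C10, C15 on C4). Compound numbers are those of the steps and of the compound list.

## Analysis of the target

The target is a cis,cis-germacranolide. A ten-membered carbocycle (C1–C10) carries two trisubstituted double bonds, C1=C10 and C4=C5, both cis within the ring. It is trans-fused at C6/C7 to an α-methylene-γ-butyrolactone (O6–C12(=O)–C11(=C13H2)–C7). C10 bears a formyl group (C14), C4 a hydroxymethyl group (C15) and C8 an (S)-2-methylbutanoate. The ring holds three contiguous stereocentres, C6 (R), C7 (R) and C8 (R): H6 and H7 are trans, while the C7–C11 and C8–O bonds are cis. The fourth centre (C2′, S) arrives with the acid. Read from their carbonyl or carbinol substituent, both ring alkenes have the geometry of an (E)-2-alkyl-2-enal (C14 trans to C2, C15 trans to C6), so both can be set by stereospecific additions to alkynes at an open-chain stage. Sensitive groups are the methylene lactone (Michael acceptor, hydride-labile), the enal, the allylic alcohol and the epimerisable α-branched ester. C14 and C15 must end at different oxidation levels although they sit in near-equivalent positions. The feature that invites the chosen move is the array O6–C6–C7–C11(=C13H2)–C12. A homoallylic alkoxide beside an acrylate is the product pattern of a [2,3]-sigmatropic shift of an O6–C13 ether, and C6 is also the γ-carbon of the C15–C4=C5 unit, hence acidic once C15 is an aldehyde. The difficulty lies in the strained medium ring with two cis trisubstituted alkenes, in setting C6–C8 on that flexible ring, and in the redox traffic between C12, C14 and C15.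

## Retrosynthetic reasoning

No skeletal bond is cut between 29 and 27. In 27, C15 is still the aldehyde that the key step needs and C14 is a diethyl acetal. Forward, a 1,2-reduction that spares the methylene lactone (via 28) and a mild acetal hydrolysis are required. Keeping C14 masked while C15 is free means the two formyl groups are never free together.

The C8–O acyl bond of 27 is cut to alcohol 25 and acid 26. The key step is expected to place O8 trans to C11 (8S in 25), so the ester bond is made with inversion. This corrects C8 and installs the side chain in one operation. Alcohol 25 comes from silyl ether 24.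

The key disconnection cuts C6–C7 of 24 and reconnects O6 to C13. This opens the ten-membered ring and the lactone together and leads to the thirteen-membered oxacycle 21. C6–C7 is the bond common to both rings and carries two of the three ring stereocentres. A transannular shift inside a thirteen-membered ether avoids closing a ten-membered ring from an open chain. Forward, 21 must be deprotonated only at C6 (dienolate 22), rearrange to alkoxide 23 with control of C6 and C7, and lactonise to 24.

The C15 aldehyde of 21 is traced to the primary silyl ether of 20. The ring of 20 is opened at C3–C4, an sp3–sp2 bond, to give 18. Both coupling partners (a terminal vinyl group and a Z-alkenyl iodide) are inert in the steps before, and the coupling keeps the C4=C5 geometry. Forward, hydroboration of 18 to 19 and an intramolecular Suzuki–Miyaura coupling are needed.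

In 18 the ether bond O6–C13 and the C7=C11 double bond are cut together. This releases alcohol 4, acrylate 16 (which supplies C11, C12 and C13) and aldehyde 12. Forward, oxa-Michael addition gives carbanion 17, which must olefinate 12 with C8 cis to the ester; that geometry is what the key step requires.

Aldehyde 12 comes from bis-silyl ether 11 and alcohol 10. Compound 10 is cut at C1–C2 and at C9–C10 around alkyne 8. Forward, syn-carbocupration with 7 gives 9, which opens epoxide 6. This sets the C1=C10 geometry and brings C8 from 5.

Iodide 4 is traced through aluminate 3 to alkyne 2, made from 1. Hydroxyl-directed hydroalumination places C15 trans to C6. Acrylate 16 comes from 13 and 14 via 15.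

## Alternatives that were turned down

Alternative 1: the textbook route is an intramolecular Barbier-type allylation. It cuts C6–C7 of the target in an open chain: bromo aldehyde A1 would be cyclised with CrCl2 (divalent chromium) to the ten-membered ring and the lactone at once. It was turned down for three reasons. The C6 aldehyde of A1 is a β,β-disubstituted enal with the formyl group cis to C3, and such enals lose their geometry easily, so the cis C4=C5 bond is at risk. The ten-membered ring must close directly from a chain at high dilution with excess metal. C15 cannot serve as an activating group, so C14 and C15 both need separate protection and redox steps.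

Alternative 2: ring-closing metathesis across C4=C5 of diene lactone A2, which would be made by an intermolecular allylation that sets C6–C8 first. The forward step would use a second-generation Grubbs catalyst. It was turned down because the new alkene is trisubstituted, allylically oxygenated and part of a strained ten-membered ring. A2 also offers the catalyst two competing 1,1-disubstituted alkenes (the methylene lactone and the C4 methylidene), and the ring geometry would not be under control.

Alternative 3: a Cope ring expansion of the elemane-type cis-divinylcyclohexane A3, cutting C2–C3 of the target and joining C5 to C10. It was turned down because a cis,cis-cyclodeca-1,5-diene can only arise from the cis-divinyl isomer through a boat transition state. The equilibrium normally favours the six-membered ring, and enal conjugation is a weak driver. A3 would also need a quaternary C10 carrying formyl and vinyl groups next to four stereocentres, which costs more than the rearrangement saves.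

Key step: step 11

## Steps

Step 1
Reactants: 1 but-2-yne-1,4-diol
Product: 2 4-(triethylsilyloxy)but-2-yn-1-ol
Conditions: Et3SiCl, imidazole, DMF, 0 °C (diol in excess)
Reagents that add atoms: chlorotriethylsilane, CC[Si](Cl)(CC)CC
Why: Statistical monosilylation of a cheap symmetrical diol; the excess diol is washed out with water.

Step 2
Reactants: 2 4-(triethylsilyloxy)but-2-yn-1-ol
Product: 4 (2Z)-3-iodo-4-(triethylsilyloxy)but-2-en-1-ol, via cyclic alkenylaluminate 3 (not isolated)
Conditions: NaAlH2(OCH2CH2OMe)2, THF, 0 °C; then I2, THF, −78 °C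
Reagents that add atoms: iodine, II
Why: Hydroxyl-directed trans-hydroalumination of the propargylic alcohol delivers hydride to C5 and aluminium to C4 inside a five-membered aluminate. Iodinolysis with retention should give the Z-iodide with iodine cis to C6, so that C15 is trans to C6.

Step 3
Reactants: 5 (R)-glycidol
Product: 6 triethyl{[(2S)-oxiran-2-yl]methoxy}silane
Conditions: Et3SiCl, Et3N, DMAP (cat.), CH2Cl2, 0 °C
Reagents that add atoms: chlorotriethylsilane, CC[Si](Cl)(CC)CC
Why: Plain O-silylation; the stereocentre is untouched and the descriptor changes only through the priority rules.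

Step 4
Reactants: 7 vinylmagnesium bromide; 8 3,3-diethoxyprop-1-yne; 6 triethyl{[(2S)-oxiran-2-yl]methoxy}silane
Product: 10 (2S,4E)-4-(diethoxymethyl)-1-(triethylsilyloxy)hepta-4,6-dien-2-ol, via dienyl vinyl cuprate 9 (not isolated)
Conditions: 7 (2 equiv), CuBr·SMe2 (1 equiv), Et2O/Me2S, −45 °C; 8, −45 to −25 °C; then 6, −25 to 0 °C; aq. NH4Cl
Reagents that add atoms: none
Why: syn-Carbocupration of the propargylic acetal puts the vinyl group on the terminal carbon (C1) and copper on C10, cis to each other. Opening of the epoxide at its CH2 with retention at the alkenyl carbon should give C2 cis to C9 and C14 trans to C2. C8 comes unchanged from glycidol.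

Step 5
Reactants: 10 (2S,4E)-4-(diethoxymethyl)-1-(triethylsilyloxy)hepta-4,6-dien-2-ol
Product: 11 (2S,4E)-4-(diethoxymethyl)-1,2-bis(triethylsilyloxy)hepta-4,6-diene
Conditions: Et3SiCl, imidazole, DMF, 0 °C to rt
Reagents that add atoms: chlorotriethylsilane, CC[Si](Cl)(CC)CC
Why: Silylation of the secondary alcohol under basic conditions that leave the acetal alone.

Step 6
Reactants: 11 (2S,4E)-4-(diethoxymethyl)-1,2-bis(triethylsilyloxy)hepta-4,6-diene
Product: 12 (2S,4E)-4-(diethoxymethyl)-2-(triethylsilyloxy)hepta-4,6-dienal
Conditions: (COCl)2, DMSO, CH2Cl2, −78 to −30 °C; then Et3N, −78 °C to rt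
Reagents that add atoms: none
Why: Under Swern conditions a primary triethylsilyl ether is cleaved and oxidised directly to the aldehyde, while the secondary one stays. Low temperature should keep the α-silyloxy aldehyde configurationally intact.

Step 7
Reactants: 13 methyl 2-[bis(2,2,2-trifluoroethoxy)phosphoryl]acetate; 14 paraformaldehyde
Product: 16 methyl 2-[bis(2,2,2-trifluoroethoxy)phosphoryl]prop-2-enoate, via hydroxymethyl adduct 15 (not isolated)
Conditions: (CH2O)n, piperidine (cat.), AcOH (cat.), toluene, reflux (Dean–Stark)
Reagents that add atoms: none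
Why: Knoevenagel methylenation of the phosphonoacetate. An alcohol-free medium avoids exchange of the trifluoroethyl esters.

Step 8
Reactants: 4 (2Z)-3-iodo-4-(triethylsilyloxy)but-2-en-1-ol; 16 methyl 2-[bis(2,2,2-trifluoroethoxy)phosphoryl]prop-2-enoate; 12 (2S,4E)-4-(diethoxymethyl)-2-(triethylsilyloxy)hepta-4,6-dienal
Product: 18 methyl (2Z,4S,6E)-6-(diethoxymethyl)-2-({[(2Z)-3-iodo-4-(triethylsilyloxy)but-2-en-1-yl]oxy}methyl)-4-(triethylsilyloxy)nona-2,6,8-trienoate, via potassium phosphonate carbanion 17 (not isolated)
Conditions: 4, KN(SiMe3)2, THF, −78 °C; 16; then 18-crown-6, 12, −78 to −40 °C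
Reagents that add atoms: none
Why: Oxa-Michael addition of the alkoxide of 4 to the phosphonoacrylate forms the O6–C13 bond and gives the stabilised carbanion without excess base. Its Still–Gennari olefination of 12 should give the Z-enoate (C8 cis to the ester, trans to C13).

Step 9
Reactants: 18 methyl (2Z,4S,6E)-6-(diethoxymethyl)-2-({[(2Z)-3-iodo-4-(triethylsilyloxy)but-2-en-1-yl]oxy}methyl)-4-(triethylsilyloxy)nona-2,6,8-trienoate
Product: 20 methyl (3Z,5S,7E,11E)-7-(diethoxymethyl)-5-(triethylsilyloxy)-11-[(triethylsilyloxy)methyl]-1-oxacyclotrideca-3,7,11-triene-3-carboxylate, via B-alkyl-9-BBN borane 19 (not isolated)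
Conditions: 9-BBN, THF, rt; then PdCl2(dppf) (cat.), AsPh3, Cs2CO3, DMF/THF/H2O, 45 °C, high dilution
Reagents that add atoms: none
Why: 9-BBN adds to the terminal CH2 of the diene only (boron on C3), leaving the trisubstituted and electron-poor alkenes. The intramolecular B-alkyl Suzuki–Miyaura coupling closes the thirteen-membered ring at C3–C4 with retention at the alkenyl iodide, so C3 ends cis to C6.

Step 10
Reactants: 20 methyl (3Z,5S,7E,11E)-7-(diethoxymethyl)-5-(triethylsilyloxy)-11-[(triethylsilyloxy)methyl]-1-oxacyclotrideca-3,7,11-triene-3-carboxylate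
Product: 21 methyl (3Z,5S,7E,11E)-7-(diethoxymethyl)-11-formyl-5-(triethylsilyloxy)-1-oxacyclotrideca-3,7,11-triene-3-carboxylate
Conditions: (COCl)2, DMSO, CH2Cl2, −78 to −30 °C; then Et3N, −78 °C to rt
Reagents that add atoms: none
Why: The same selective Swern oxidation turns the primary allylic silyl ether at C15 into the enal and keeps the secondary silyl ether at C8. The E-enal geometry is the stable one.

Step 11
Reactants: 21 methyl (3Z,5S,7E,11E)-7-(diethoxymethyl)-11-formyl-5-(triethylsilyloxy)-1-oxacyclotrideca-3,7,11-triene-3-carboxylate
Product: 24 (3aS,4S,6E,10E,11aR)-6-(diethoxymethyl)-3-methylidene-2-oxo-4-(triethylsilyloxy)-2,3,3a,4,5,8,9,11a-octahydrocyclodeca[b]furan-10-carbaldehyde, via potassium dienolate 22 (not isolated), via potassium alkoxide 23 (not isolated)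
Conditions: KN(SiMe3)2, 18-crown-6, THF, −78 to −30 °C (inverse addition, 0.01 M); AcOH, −78 °C; then PPTS (cat.), CH2Cl2, rt
Reagents that add atoms: none
Why: Proposed new method: the silylamide removes a C6 proton, the only protons of 21 that are vinylogous to an aldehyde (γ to C15 through C4=C5; the ester γ-proton at C8 is several pKa units weaker), and dienolate 22 undergoes a concerted, polar [2,3]-sigmatropic (Wittig-type) shift in which C6 bonds to C7 while the C13–O bond breaks and C11=C13 appears, the ester on C11 lowering the allyl acceptor orbital so that even a stabilised dienolate should react below 0 °C. The closest known reactions are the transannular [2,3]-Wittig ring contraction of thirteen-membered diallylic ethers with alkyllithium bases, the [2,3]-Wittig rearrangement of α-allyloxy carbonyl enolates and the SN2′ addition–elimination of carbon nucleophiles on 2-(alkoxymethyl)acrylates; what is new is the vinylogous (dienolate) donor. The ten-membered carbocycle is closed by transannular C6–C7 bonding through a five-membered envelope transition state (ring contraction 13 to 10), and the lactone by 5-exo-trig acyl substitution of alkoxide 23 on the C12 ester. C6 and C7 are set together: the allyl unit has C8 trans to C13, and with the dienolate chain exo on the envelope this geometry gives the anti pair, that is the trans-fused lactone. The face of C7 is chosen by C8: allylic strain with the cis ester holds H8 in the alkene plane and C6 adds anti to the C8–O bond (Felkin–Anh sense), on the side where C9 and the tether lie, so the 8S centre should lead to the 6R,7R arrangement of the target with O8 trans to C11 (C7 is labelled 3aS in 24 only because the silyloxy carbon outranks C6). The step needs γ- over α-reactivity of the dienolate, which the five-membered array provides because only C6 is within reach of C7 and a concerted shift from C4 would be an eight-electron process. It also needs the C4=C5 geometry to survive, which the s-trans dienolate formed from the E-enal should ensure. The cold acetic acid quench before lactonisation limits epimerisation at C6 by methoxide.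

Step 12
Reactants: 24 (3aS,4S,6E,10E,11aR)-6-(diethoxymethyl)-3-methylidene-2-oxo-4-(triethylsilyloxy)-2,3,3a,4,5,8,9,11a-octahydrocyclodeca[b]furan-10-carbaldehyde
Product: 25 (3aR,4S,6E,10E,11aR)-6-(diethoxymethyl)-4-hydroxy-3-methylidene-2-oxo-2,3,3a,4,5,8,9,11a-octahydrocyclodeca[b]furan-10-carbaldehyde
Conditions: Bu4NF, AcOH (1:1), THF, 0 °C
Reagents that add atoms: none
Why: Buffered fluoride removes the secondary triethylsilyl group without base-induced damage to the enal or the methylene lactone, and without acid that could tie O8 to the C14 acetal.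

Step 13
Reactants: 25 (3aR,4S,6E,10E,11aR)-6-(diethoxymethyl)-4-hydroxy-3-methylidene-2-oxo-2,3,3a,4,5,8,9,11a-octahydrocyclodeca[b]furan-10-carbaldehyde; 26 (2S)-2-methylbutanoic acid
Product: 27 (3aR,4R,6E,10E,11aR)-6-(diethoxymethyl)-10-formyl-3-methylidene-2-oxo-2,3,3a,4,5,8,9,11a-octahydrocyclodeca[b]furan-4-yl (2S)-2-methylbutanoate
Conditions: PPh3, DIAD, toluene, 0 °C (betaine preformed), then 25 and 26, 0 °C to rt
Reagents that add atoms: none
Why: Mitsunobu esterification displaces the activated C8 oxygen by the carboxylate with inversion, so the 8S alcohol should give the 8R ester with O8 cis to C11. C2′ of the acid is not involved and keeps its S configuration.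

Step 14
Reactants: 27 (3aR,4R,6E,10E,11aR)-6-(diethoxymethyl)-10-formyl-3-methylidene-2-oxo-2,3,3a,4,5,8,9,11a-octahydrocyclodeca[b]furan-4-yl (2S)-2-methylbutanoate
Product: 29 (3aR,4R,6E,10E,11aR)-6-formyl-10-(hydroxymethyl)-3-methylidene-2-oxo-2,3,3a,4,5,8,9,11a-octahydrocyclodeca[b]furan-4-yl (2S)-2-methylbutanoate, via allylic alcohol acetal 28 (not isolated)
Conditions: NaBH4, CeCl3·7H2O, EtOH/THF, −40 °C; acetone; then aq. oxalic acid, THF, rt
Reagents that add atoms: water, O
Why: Luche conditions should reduce the C15 enal 1,2 and faster than borohydride can add to the methylene lactone or touch the esters. Mild aqueous acid then hydrolyses the allylic diethyl acetal to the C14 enal, whose E geometry is the stable one.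

## Compound list

1 | but-2-yne-1,4-diol | OCC#CCO | starting material
2 | 4-(triethylsilyloxy)but-2-yn-1-ol | OCC#CCO[Si](CC)(CC)CC | intermediate
3 | sodium cyclic alkenylaluminate from 2 (Al on C4 and on O6, two 2-methoxyethoxy ligands) | [Na+].COCCO[Al-]1(OCCOC)OCC=C1CO[Si](CC)(CC)CC | intermediate
4 | (2Z)-3-iodo-4-(triethylsilyloxy)but-2-en-1-ol | OC/C=C(\I)CO[Si](CC)(CC)CC | intermediate
5 | (R)-glycidol, (2R)-oxiran-2-ylmethanol | OC[C@@H]1CO1 | starting material
6 | triethyl{[(2S)-oxiran-2-yl]methoxy}silane | CC[Si](CC)(CC)OC[C@@H]1CO1 | intermediate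
7 | vinylmagnesium bromide | C=C[Mg]Br | starting material
8 | 3,3-diethoxyprop-1-yne | C#CC(OCC)OCC | starting material
9 | bromomagnesium [(3Z)-5,5-diethoxypenta-1,3-dien-4-yl](vinyl)cuprate | C=C/C=C(\[Cu-]C=C)C(OCC)OCC.[Mg+]Br | intermediate
10 | (2S,4E)-4-(diethoxymethyl)-1-(triethylsilyloxy)hepta-4,6-dien-2-ol | CC[Si](CC)(CC)OC[C@@H](O)C/C(=C\C=C)C(OCC)OCC | intermediate
11 | (2S,4E)-4-(diethoxymethyl)-1,2-bis(triethylsilyloxy)hepta-4,6-diene | CC[Si](CC)(CC)OC[C@@H](O[Si](CC)(CC)CC)C/C(=C\C=C)C(OCC)OCC | intermediate
12 | (2S,4E)-4-(diethoxymethyl)-2-(triethylsilyloxy)hepta-4,6-dienal | O=C[C@@H](O[Si](CC)(CC)CC)C/C(=C\C=C)C(OCC)OCC | intermediate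
13 | methyl 2-[bis(2,2,2-trifluoroethoxy)phosphoryl]acetate | COC(=O)CP(=O)(OCC(F)(F)F)OCC(F)(F)F | starting material
14 | paraformaldehyde (as formaldehyde) | C=O | starting material
15 | methyl 2-[bis(2,2,2-trifluoroethoxy)phosphoryl]-3-hydroxypropanoate | COC(=O)C(CO)P(=O)(OCC(F)(F)F)OCC(F)(F)F | intermediate
16 | methyl 2-[bis(2,2,2-trifluoroethoxy)phosphoryl]prop-2-enoate | COC(=O)C(=C)P(=O)(OCC(F)(F)F)OCC(F)(F)F | intermediate
17 | potassium salt of methyl 2-[bis(2,2,2-trifluoroethoxy)phosphoryl]-3-{[(2Z)-3-iodo-4-(triethylsilyloxy)but-2-en-1-yl]oxy}propanoate (C2 carbanion) | [K+].COC(=O)[C-](COC/C=C(\I)CO[Si](CC)(CC)CC)P(=O)(OCC(F)(F)F)OCC(F)(F)F | intermediate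
18 | methyl (2Z,4S,6E)-6-(diethoxymethyl)-2-({[(2Z)-3-iodo-4-(triethylsilyloxy)but-2-en-1-yl]oxy}methyl)-4-(triethylsilyloxy)nona-2,6,8-trienoate | CC[Si](CC)(CC)OC/C(I)=C/COC/C(C(=O)OC)=C/[C@@H](O[Si](CC)(CC)CC)C/C(=C\C=C)C(OCC)OCC | intermediate
19 | B-alkyl-9-BBN adduct of 18 (boron on C3, the former terminal carbon of the diene) | CC[Si](CC)(CC)OC/C(I)=C/COC/C(C(=O)OC)=C/[C@@H](O[Si](CC)(CC)CC)C/C(=C\CCB1C2CCCC1CCC2)C(OCC)OCC | intermediate
20 | methyl (3Z,5S,7E,11E)-7-(diethoxymethyl)-5-(triethylsilyloxy)-11-[(triethylsilyloxy)methyl]-1-oxacyclotrideca-3,7,11-triene-3-carboxylate | O1C/C=C(/CO[Si](CC)(CC)CC)CC/C=C(/C(OCC)OCC)C[C@H](O[Si](CC)(CC)CC)/C=C(\C(=O)OC)C1 | intermediate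
21 | methyl (3Z,5S,7E,11E)-7-(diethoxymethyl)-11-formyl-5-(triethylsilyloxy)-1-oxacyclotrideca-3,7,11-triene-3-carboxylate | O1C/C=C(/C=O)CC/C=C(/C(OCC)OCC)C[C@H](O[Si](CC)(CC)CC)/C=C(\C(=O)OC)C1 | intermediate
22 | potassium dienolate of 21 (O15–C15=C4–C5=C6 inside the thirteen-membered ring) | [K+].[O-]C=C1CC/C=C(/C(OCC)OCC)C[C@H](O[Si](CC)(CC)CC)/C=C(\C(=O)OC)COC=C1 | intermediate
23 | potassium alkoxide of the ring-contracted hydroxy ester (ten-membered ring, C6–O−, C7 bearing the 2-(methoxycarbonyl)vinyl group, 8-silyloxy) | C=C(C(=O)OC)[C@H]1[C@H]([O-])/C=C(/C=O)CC/C=C(/C(OCC)OCC)C[C@@H]1O[Si](CC)(CC)CC.[K+] | intermediate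
24 | (3aS,4S,6E,10E,11aR)-6-(diethoxymethyl)-3-methylidene-2-oxo-4-(triethylsilyloxy)-2,3,3a,4,5,8,9,11a-octahydrocyclodeca[b]furan-10-carbaldehyde (8α-silyloxy, 6α,12-olide) | C=C1C(=O)O[C@@H]2/C=C(/C=O)CC/C=C(/C(OCC)OCC)C[C@H](O[Si](CC)(CC)CC)[C@@H]12 | intermediate
25 | (3aR,4S,6E,10E,11aR)-6-(diethoxymethyl)-4-hydroxy-3-methylidene-2-oxo-2,3,3a,4,5,8,9,11a-octahydrocyclodeca[b]furan-10-carbaldehyde | C=C1C(=O)O[C@@H]2/C=C(/C=O)CC/C=C(/C(OCC)OCC)C[C@H](O)[C@@H]12 | intermediate
26 | (2S)-2-methylbutanoic acid | CC[C@H](C)C(=O)O | starting material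
27 | (3aR,4R,6E,10E,11aR)-6-(diethoxymethyl)-10-formyl-3-methylidene-2-oxo-2,3,3a,4,5,8,9,11a-octahydrocyclodeca[b]furan-4-yl (2S)-2-methylbutanoate | C=C1C(=O)O[C@@H]2/C=C(/C=O)CC/C=C(/C(OCC)OCC)C[C@@H](OC(=O)[C@@H](C)CC)[C@@H]12 | intermediate
28 | (3aR,4R,6E,10E,11aR)-6-(diethoxymethyl)-10-(hydroxymethyl)-3-methylidene-2-oxo-2,3,3a,4,5,8,9,11a-octahydrocyclodeca[b]furan-4-yl (2S)-2-methylbutanoate | C=C1C(=O)O[C@@H]2/C=C(/CO)CC/C=C(/C(OCC)OCC)C[C@@H](OC(=O)[C@@H](C)CC)[C@@H]12 | intermediate
29 | (3aR,4R,6E,10E,11aR)-6-formyl-10-(hydroxymethyl)-3-methylidene-2-oxo-2,3,3a,4,5,8,9,11a-octahydrocyclodeca[b]furan-4-yl (2S)-2-methylbutanoate (CNP0168859.6) | C=C1C(=O)O[C@@H]2/C=C(/CO)CC/C=C(/C=O)C[C@@H](OC(=O)[C@@H](C)CC)[C@@H]12 | target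

## Step count and risk

Total step count: 14. Longest linear sequence: 11 steps (5 → 6 → 10 → 11 → 12 → 18 → 20 → 21 → 24 → 25 → 27 → 29, steps 3–6 and 8–14).

Step 11 (key step, proposed new method). Several things may go wrong:
- The dienolate may react through C4 (α-attack on the acrylate) or by intermolecular aldol addition.
- The base may remove the C8 proton instead, followed by loss of the C13 alkoxide and opening of the macrocycle.
- The rearrangement may be too slow below the temperature at which the dienolate decomposes.
- Facial selectivity at C7 may be poor, or C6 may epimerise through re-enolisation by the liberated methoxide.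
- If the sense of 1,2-induction from C8 were the opposite one, the enantiomeric epoxide series and an esterification with retention would be used instead of steps 3 and 13 as written.

The fallback uses known chemistry and sets out from 20. The ester of 20 would be reduced with i-Bu2AlH to the macrocyclic allylic alcohol F1. Treatment with excess n-BuLi in THF/HMPA at −78 °C (the C12 alkoxide forms first and disfavours metalation at the neighbouring C13) would effect the classical transannular [2,3]-Wittig ring contraction to the ring-contracted diol F2. Oxidative lactonisation of the 1,4-diol with TEMPO/PhI(OAc)2 would give the silyl-protected lactone F3. The selective Swern oxidation of its primary silyl ether returns to the route at 24. The known weak point of this variant is the site of metalation (C6 against C13 or C15).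

Step 4. The alkenyl ligand may transfer poorly in the carbocupration. The α-acetal alkenylcopper 9 may lose ethoxide to an allenyl ether before the slow epoxide opening. The fallback sets out from 8: deprotonation (n-BuLi) and addition to paraformaldehyde gives 4,4-diethoxybut-2-yn-1-ol F4. The hydroalumination–iodination of step 2 then gives (2Z)-4,4-diethoxy-3-iodobut-2-en-1-ol F5. MnO2 oxidation gives (2Z)-4,4-diethoxy-3-iodobut-2-enal F6, and Wittig methylenation (Ph3P=CH2) gives (3Z)-5,5-diethoxy-4-iodopenta-1,3-diene F7. Iodine–magnesium exchange (i-PrMgCl·LiCl, −40 °C) and CuI-catalysed opening of epoxide 6 return to the route at 10.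

Step 9. Oligomerisation at the concentrations needed for transmetalation, protodeboronation or β-hydride elimination of the alkylborane, and slow oxidative addition at the hindered iodide may all lower the ring closure. The fallback sets out from 18: hydroboration to 19 followed by iodinolysis (I2, NaOMe) gives the primary iodide F8. Selective zinc insertion into the alkyl iodide (Zn, LiCl, THF) and an intramolecular Negishi coupling with Pd(PPh3)4 under base-free, anhydrous conditions come back to the route at 20.

Step 13. The activated C8 alcohol may eliminate towards C9 (a conjugated diene would result), substitution at the hindered secondary centre may be slow, and the phosphine may add to the methylene lactone. The fallback sets out from 25. The alcohol is converted with ClCH2SO2Cl and pyridine into the chloromethanesulfonate F9, which is displaced with the cesium salt of 26 (Cs2CO3, 18-crown-6, toluene). This separates activation from a phosphine-free SN2 inversion and comes back at 27.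

## Further compounds

F1 | step 11 | 3-(hydroxymethyl) analogue of 20 (ester reduced to the C12 allylic alcohol) | O1C/C=C(/CO[Si](CC)(CC)CC)CC/C=C(/C(OCC)OCC)C[C@H](O[Si](CC)(CC)CC)/C=C(\CO)C1
F2 | step 11 | ring-contracted diol (ten-membered ring, 6-OH, C7 bearing 3-hydroxyprop-1-en-2-yl, 8-silyloxy, 15-silyloxy) | C=C(CO)[C@H]1[C@H](O)/C=C(/CO[Si](CC)(CC)CC)CC/C=C(/C(OCC)OCC)C[C@@H]1O[Si](CC)(CC)CC
F3 | step 11 | 15-O-triethylsilyl analogue of 24 (C15 as CH2OSiEt3) | C=C1C(=O)O[C@@H]2/C=C(/CO[Si](CC)(CC)CC)CC/C=C(/C(OCC)OCC)C[C@H](O[Si](CC)(CC)CC)[C@@H]12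
F4 | step 4 | 4,4-diethoxybut-2-yn-1-ol | OCC#CC(OCC)OCC
F5 | step 4 | (2Z)-4,4-diethoxy-3-iodobut-2-en-1-ol | OC/C=C(\I)C(OCC)OCC
F6 | step 4 | (2Z)-4,4-diethoxy-3-iodobut-2-enal | O=C/C=C(\I)C(OCC)OCC
F7 | step 4 | (3Z)-5,5-diethoxy-4-iodopenta-1,3-diene | C=C/C=C(\I)C(OCC)OCC
F8 | step 9 | primary iodide from 18 (C3 iodide in place of the terminal vinyl group) | CC[Si](CC)(CC)OC/C(I)=C/COC/C(C(=O)OC)=C/[C@@H](O[Si](CC)(CC)CC)C/C(=C\CCI)C(OCC)OCC
F9 | step 13 | chloromethanesulfonate of 25 | C=C1C(=O)O[C@@H]2/C=C(/C=O)CC/C=C(/C(OCC)OCC)C[C@H](OS(=O)(=O)CCl)[C@@H]12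
A1 | alternative 1 | open-chain bromo aldehyde for the Barbier-type cyclisation (C6 aldehyde, C13 bromide) | O=C/C=C(/CO[Si](CC)(CC)CC)CC/C=C(/C(OCC)OCC)C[C@@H](O[Si](CC)(CC)CC)/C=C(\CBr)C(=O)OC
A2 | alternative 2 | diene lactone for ring-closing metathesis across C4=C5 | C=C1C(=O)O[C@H](C=C)[C@H]1[C@H](OC(=O)[C@@H](C)CC)C/C(=C\CCC(=C)CO[Si](C)(C)C(C)(C)C)C(OCC)OCC
A3 | alternative 3 | elemane-type cis-divinylcyclohexane lactone for the Cope ring expansion | O=C[C@@]1(C=C)C[C@@H](OC(=O)[C@@H](C)CC)[C@H]2C(=C)C(=O)O[C@@H]2[C@@H]1C(=C)CO
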